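**Retrosynthetic overview**
- The route rests on C2' of the piperidine ring. It is the only stereocentre and is bonded to N1' and to C6 of flavone ring A. It therefore maps onto an aryl ketone carbon, and C6' maps onto a primary chloride at the end of the same chain.
- Key disconnections are C2'–N1' and N1'–C6'. An (R)-selective transaminase aminates the aryl 4-chlorobutyl ketone, and the new amine closes the piperidine ring, which is the first ring made.
- Ring C is made second and last. O1–C8a comes from CuI-catalysed O-arylation of a 1,3-diketone at an aryl bromide para to C2', which allows only the 6-substituted flavone. C2–C3 comes from Claisen benzoylation (ring B is bought as methyl benzoate), and C4–C4a from acylation of an aryllithium formed between Br and OMe.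
- Ring A is bought as 4-bromo-2,6-dimethoxybenzaldehyde. Addition of 4-chlorobutylmagnesium bromide followed by oxidation gives the chloroketone, and both methyl ethers are cleaved in the last step.

Key step: step 3

Assumption: C2' is read from the SMILES as (R) (N1' > C6 of ring A > C3' > H). This priority order holds in every intermediate, so the descriptor does not change along the route.

**Step 1**
Reactants: 1 4-bromo-2,6-dimethoxybenzaldehyde; 2 1-bromo-4-chlorobutane
Product: 4 (±)-1-(4-bromo-2,6-dimethoxyphenyl)-5-chloropentan-1-ol, via 4-chlorobutylmagnesium bromide 3 (not isolated)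
Conditions: 2, Mg, THF, 25–30 °C; then 1, THF, −20 → 0 °C; aqueous work-up
Reagents that add atoms: none
Why: Grignard addition: magnesium inserts into the weaker C–Br bond of 2 and spares the C–Cl bond, and the primary alkylmagnesium bromide 3 adds to the aldehyde at or below 0 °C much faster than it exchanges with the aryl bromide or than the magnesium alkoxide attacks the chloride, while the carbinol centre forms racemic and is erased in step 2.

**Step 2**
Reactants: 4 (±)-1-(4-bromo-2,6-dimethoxyphenyl)-5-chloropentan-1-ol
Product: 5 1-(4-bromo-2,6-dimethoxyphenyl)-5-chloropentan-1-one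
Conditions: IBX (2-iodoxybenzoic acid, 1.5 equiv), DMSO, rt
Reagents that add atoms: none
Why: Hypervalent-iodine (IBX) oxidation of a secondary benzylic alcohol to the aryl ketone runs without strong acid or base, so the ionisable 2,6-dimethoxybenzylic alcohol, the primary chloride and the aryl bromide should all survive.

**Step 3**
Reactants: 5 1-(4-bromo-2,6-dimethoxyphenyl)-5-chloropentan-1-one; 6 isopropylamine
Product: 8 (2R)-2-(4-bromo-2,6-dimethoxyphenyl)piperidine, via (1R)-amino chloride 7 (not isolated)
Conditions: evolved (R)-selective ω-transaminase (ATA-117 family, variant selected on 5), PLP (1 mM), 6 (1 M), potassium phosphate buffer (100 mM, pH 8), DMSO (20% v/v), 40 °C; then aq NaOH, 40 °C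
Reagents that add atoms: isopropylamine (6), CC(C)N
Why: Proposed new method: isopropylamine 6 charges the PLP cofactor to pyridoxamine phosphate and leaves as acetone, the cofactor amine condenses with ketone 5 to a ketimine, a prototropic shift passes through a planar quinonoid carbanion, the active-site lysine protonates C2' from one face only, and hydrolysis releases amino chloride 7. The closest known reaction type is the transaminase-triggered cyclisation of aryl ω-chloroalkyl ketones to 2-arylpyrrolidines and 2-arylpiperidines, which has been shown for aryl groups without two ortho substituents, so a variant with a widened large pocket must first be found by screening and directed evolution on 5. The piperidine ring closes by 6-exo-tet SN2 attack of the new primary amine N1' on C6' with loss of chloride, finished by the basic hold at the end, and this irreversible step removes the amine from the otherwise unfavourable transamination equilibrium. C2' is controlled by the enzyme alone: the aryl group must lie in the large pocket and the chlorobutyl chain in the small one, the arrangement by which (R)-selective enzymes of this family give (R)-1-arylalkylamines. The face selectivity rests on the large difference in shape between the broad 4-bromo-2,6-dimethoxyphenyl group and the slim unbranched chain, and the chemoselectivity for C=O over C–Cl rests on the primary chloride being slow in intermolecular substitution at pH 8, where the amine donor is almost fully protonated, whereas the aryl bromide and the ethers are inert in buffer. The two ortho methoxy groups twist the carbonyl group out of conjugation with the ring, which should make it more electrophilic and its amination less uphill than for a planar aryl ketone, and the near-neutral to basic aqueous medium cannot ionise the benzylic C2'–N1' bond.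

**Step 4**
Reactants: 8 (2R)-2-(4-bromo-2,6-dimethoxyphenyl)piperidine
Product: 9 (2R)-2-(4-bromo-2,6-dimethoxyphenyl)-1-methylpiperidine
Conditions: 37% aq HCHO, NaBH(OAc)3, ClCH2CH2Cl, rt
Reagents that add atoms: formaldehyde, C=O
Why: Reductive amination with NaBH(OAc)3: formaldehyde is small enough to reach the hindered secondary amine, the iminium ion is reduced at room temperature, both aryl positions ortho to C2' are blocked so no Pictet–Spengler-type closure can compete, and C2' is untouched because no hot acid (as in an Eschweiler–Clarke methylation) is used.

**Step 5**
Reactants: 9 (2R)-2-(4-bromo-2,6-dimethoxyphenyl)-1-methylpiperidine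
Product: 11 1-{6-bromo-2,4-dimethoxy-3-[(2R)-1-methylpiperidin-2-yl]phenyl}ethan-1-one, via aryllithium 10 (not isolated)
Conditions: lithium 2,2,6,6-tetramethylpiperidide (LiTMP, from 2,2,6,6-tetramethylpiperidine and n-BuLi, 1.3 equiv), THF, −78 °C; then MeC(O)N(OMe)Me, −78 → −40 °C; aqueous work-up
Reagents that add atoms: N-methoxy-N-methylacetamide, CC(=O)N(C)OC
Why: Directed ortho-metalation followed by a Weinreb ketone synthesis: the two remaining aromatic C–H bonds are equivalent by rotation about the aryl–C2' bond and each lies between OMe and Br, which makes it the most acidic site of 9, aryllithium 10 is kept at −78 °C so that LiBr is not lost, the chelated tetrahedral adduct stops at the ketone, and the acid-free medium (unlike a Friedel–Crafts acetylation on the ammonium salt) endangers neither the methyl ether next to the new acetyl group nor the benzylic C2'–N1' bond.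

**Step 6**
Reactants: 11 1-{6-bromo-2,4-dimethoxy-3-[(2R)-1-methylpiperidin-2-yl]phenyl}ethan-1-one; 12 methyl benzoate
Product: 13 1-{6-bromo-2,4-dimethoxy-3-[(2R)-1-methylpiperidin-2-yl]phenyl}-3-phenylpropane-1,3-dione (drawn as the diketo tautomer)
Conditions: NaH (2.5 equiv), 12 (1.5 equiv), THF, 65 °C; aqueous work-up
Reagents that add atoms: methyl benzoate (12), COC(=O)c1ccccc1
Why: Crossed Claisen condensation: only 11 can form an enolate, its own carbonyl group is shielded by two ortho substituents so self-condensation is slow, methyl benzoate has no α-hydrogen, and irreversible deprotonation of the 1,3-diketone drives the reaction, while the C2'–H bond is far too weakly acidic to be touched.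

**Step 7**
Reactants: 13 1-{6-bromo-2,4-dimethoxy-3-[(2R)-1-methylpiperidin-2-yl]phenyl}-3-phenylpropane-1,3-dione
Product: 14 5,7-dimethoxy-6-[(2R)-1-methylpiperidin-2-yl]-2-phenyl-4H-chromen-4-one
Conditions: CuI (10 mol %), 1,10-phenanthroline (20 mol %), K2CO3 (2 equiv), DMF, 110 °C
Reagents that add atoms: none
Why: Intramolecular Ullmann-type C–O coupling, known for 1-(2-bromoaryl)-1,3-diketones as a flavone synthesis: the enolate oxygen of the benzoyl end replaces the bromide that is activated by the ortho aroyl group and closes the six-membered ring C (O1–C8a), attack through carbon would need a four-membered ring, and since bromine sits para to C2' only the 6-substituted flavone can arise.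

**Step 8**
Reactants: 14 5,7-dimethoxy-6-[(2R)-1-methylpiperidin-2-yl]-2-phenyl-4H-chromen-4-one
Product: 15 5,7-dihydroxy-6-[(2R)-1-methylpiperidin-2-yl]-2-phenyl-4H-chromen-4-one (target)
Conditions: BBr3 (6 equiv), CH2Cl2, −78 °C → rt; then cold aq NaHCO3 to pH 7–8
Reagents that add atoms: none
Why: Lewis-acid cleavage of aryl methyl ethers with BBr3: one equivalent each is taken up by N1' and by the C4 carbonyl, the 5-ether falls first with chelation help and the 7-ether at room temperature, boron bound to the pyranone makes ring A electron-poor and so should hold back ionisation of the C2'–N1' bond, and a cold quench near neutral pH avoids the ortho-quinone methide path that could racemise C2'.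

**Compound list**
1 | 4-bromo-2,6-dimethoxybenzaldehyde | COc1cc(Br)cc(OC)c1C=O | starting material
2 | 1-bromo-4-chlorobutane | ClCCCCBr | starting material
3 | 4-chlorobutylmagnesium bromide | ClCCCC[Mg]Br | intermediate (not isolated)
4 | (±)-1-(4-bromo-2,6-dimethoxyphenyl)-5-chloropentan-1-ol | OC(CCCCCl)c1c(OC)cc(Br)cc1OC | intermediate
5 | 1-(4-bromo-2,6-dimethoxyphenyl)-5-chloropentan-1-one | O=C(CCCCCl)c1c(OC)cc(Br)cc1OC | intermediate
6 | isopropylamine (propan-2-amine) | CC(C)N | starting material
7 | (1R)-1-(4-bromo-2,6-dimethoxyphenyl)-5-chloropentan-1-amine | N[C@H](CCCCCl)c1c(OC)cc(Br)cc1OC | intermediate (not isolated)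
8 | (2R)-2-(4-bromo-2,6-dimethoxyphenyl)piperidine | N1CCCC[C@@H]1c1c(OC)cc(Br)cc1OC | intermediate
9 | (2R)-2-(4-bromo-2,6-dimethoxyphenyl)-1-methylpiperidine | CN1CCCC[C@@H]1c1c(OC)cc(Br)cc1OC | intermediate
10 | {6-bromo-2,4-dimethoxy-3-[(2R)-1-methylpiperidin-2-yl]phenyl}lithium | CN1CCCC[C@@H]1c1c(OC)cc(Br)c([Li])c1OC | intermediate (not isolated)
11 | 1-{6-bromo-2,4-dimethoxy-3-[(2R)-1-methylpiperidin-2-yl]phenyl}ethan-1-one | CN1CCCC[C@@H]1c1c(OC)cc(Br)c(C(C)=O)c1OC | intermediate
12 | methyl benzoate | COC(=O)c1ccccc1 | starting material
13 | 1-{6-bromo-2,4-dimethoxy-3-[(2R)-1-methylpiperidin-2-yl]phenyl}-3-phenylpropane-1,3-dione | CN1CCCC[C@@H]1c1c(OC)cc(Br)c(C(=O)CC(=O)c2ccccc2)c1OC | intermediate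
14 | 5,7-dimethoxy-6-[(2R)-1-methylpiperidin-2-yl]-2-phenyl-4H-chromen-4-one | CN1CCCC[C@@H]1c1c(OC)cc2oc(-c3ccccc3)cc(=O)c2c1OC | intermediate
15 | 5,7-dihydroxy-6-[(2R)-1-methylpiperidin-2-yl]-2-phenyl-4H-chromen-4-one | CN1CCCC[C@@H]1c1c(O)cc2oc(-c3ccccc3)cc(=O)c2c1O | target

Total step count: 8. Longest linear sequence: 8 steps (1 or 2 to 15).

**Steps most likely to fail**

**Step 3 (key step).**
- What may go wrong: the doubly ortho-substituted aryl ketone may not enter the active site at a useful rate. Widening the pocket may cost facial selectivity. Slow turnover leaves time for hydrolysis or aminolysis of the chloride.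
- The fallback uses auxiliary control and known chemistry. It sets out from 1 and 3 and comes back at 8.
- Aldehyde 1 is condensed with (S)-2-methylpropane-2-sulfinamide (Ti(OEt)4, THF) to the (S_S,E)-N-sulfinyl aldimine F1.
- Grignard reagent 3 is added in CH2Cl2 at −48 °C. The closed chair transition state, with magnesium bound to the sulfinyl oxygen and the tert-butyl group equatorial, should deliver the chain to the face that gives the (S_S,R)-sulfinamide F2. The diastereomers can be separated by chromatography.
- KOt-Bu in THF closes the ring by 6-exo-tet N-alkylation to the N-sulfinylpiperidine F3.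
- HCl in MeOH at 0 °C removes the sulfinyl group and gives 8.
- If the ortho methoxy groups chelate magnesium and reverse the sense of addition, the (R)-sulfinamide is used instead.

**Step 5.**
- What may go wrong: the aryllithium may lose LiBr (aryne formation). The electron-rich ring may be deprotonated incompletely. The acetamide may transfer a proton instead of being attacked.
- The fallback sets out from 9 and comes back at 11.
- Electrophilic iodination of the trifluoroacetate salt of 9 (NIS, TFA, MeCN, 0 °C) at the only open ring position gives the aryl iodide F4.
- Iodine–magnesium exchange with i-PrMgCl·LiCl (THF, −20 °C) is much faster at the C–I than at the C–Br bond. It gives the arylmagnesium chloride F5, which holds its ortho bromide far better than the lithium compound.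
- N-methoxy-N-methylacetamide (−20 → 0 °C) then gives 11.

**Step 8.**
- What may go wrong: the C2'–N1' bond may open reversibly, pushed by the freed 5- and 7-oxygen atoms while nitrogen is bound to boron or to a proton. This would erode the enantiomeric purity during cleavage or quench.
- The fallback restores the purity instead of guarding it. It sets out from 15 of lowered purity and comes back at 15.
- The base is crystallised from ethanol as its dibenzoyltartrate salt F6. The enantiomer of the acid that gives the less soluble salt with the (R)-base has to be chosen by trial.
- The salt is recrystallised and 15 is released with cold aq NaHCO3.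
- Because the erosion path is a reversible opening and closing at C2', a warm slurry of the salt could in principle funnel both enantiomers into the less soluble salt (crystallisation-induced diastereomer transformation).

**Further compounds**
F1 | step 3 | (S_S,E)-N-(4-bromo-2,6-dimethoxybenzylidene)-2-methylpropane-2-sulfinamide | CC(C)(C)[S@](=O)/N=C/c1c(OC)cc(Br)cc1OC
F2 | step 3 | (S_S)-N-[(1R)-1-(4-bromo-2,6-dimethoxyphenyl)-5-chloropentyl]-2-methylpropane-2-sulfinamide | CC(C)(C)[S@](=O)N[C@H](CCCCCl)c1c(OC)cc(Br)cc1OC
F3 | step 3 | (2R)-2-(4-bromo-2,6-dimethoxyphenyl)-1-[(S)-2-methylpropane-2-sulfinyl]piperidine | CC(C)(C)[S@](=O)N1CCCC[C@@H]1c1c(OC)cc(Br)cc1OC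
F4 | step 5 | (2R)-2-(4-bromo-3-iodo-2,6-dimethoxyphenyl)-1-methylpiperidine | CN1CCCC[C@@H]1c1c(OC)cc(Br)c(I)c1OC
F5 | step 5 | {6-bromo-2,4-dimethoxy-3-[(2R)-1-methylpiperidin-2-yl]phenyl}magnesium chloride | CN1CCCC[C@@H]1c1c(OC)cc(Br)c([Mg]Cl)c1OC
F6 | step 8 | 1:1 salt of 15 with one enantiomer of 2,3-bis(benzoyloxy)butanedioic acid (acid stereochemistry not shown) | CN1CCCC[C@@H]1c1c(O)cc2oc(-c3ccccc3)cc(=O)c2c1O.OC(=O)C(OC(=O)c1ccccc1)C(OC(=O)c1ccccc1)C(O)=O
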